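The electrophile is the small charge here, the limiting reagent: 0.050 M of it meets 2.00 equiv of nucleophile, while free base runs in over 10 min.

| flask | electrophile | nucleophile | free base | remark | time |
|---|---|---|---|---|---|
| cedar | 0.050 M | 2 equiv | 2.7 equiv (fed, over 10 min) | run made earlier; the fed solution adds 1.0 times the starting volume |  |
| elm | 0.050 M | 2 equiv | 4.9 equiv (fed, over 10 min) | run made earlier; the fed solution adds 1.0 times the starting volume |  |
| Friday's | 0.050 M | 2.00 equiv | 3.00 equiv (fed, over 10 min) | the fed solution adds 1.0 times the starting volume | 50 min |
| Saturday's | 0.050 M | 2.00 equiv | 3.90 equiv (fed, over 10 min) | the fed solution adds 1.0 times the starting volume | 50 min |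
| Thursday's | 0.050 M | 2.00 equiv | 5.10 equiv (fed, over 10 min) | the fed solution adds 1.0 times the starting volume | 50 min |

| run | time / min | electrophile / % | target / % |
|---|---|---|---|
| cedar | 10.0 | 70 | 18 |
| cedar | 20.0 | 62 | 27 |
| cedar | 30.0 | 49 | 37 |
| cedar | 40.0 | 49 | 38 |
| cedar | 50.0 | 41 | 42 |
| elm | 10.0 | 74 | 15 |
| elm | 20.0 | 61 | 29 |
| elm | 30.0 | 54 | 36 |
| elm | 40.0 | 46 | 39 |
| elm | 50.0 | 42 | 44 |

(readings scatter by 2 percentage points)

- percentages count the electrophile that a species holds: one idle adduct counts as two
- target is meant together with its idle adduct
- every charge counts on the volume at the start, and the solution that is fed holds the whole dose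
- reactions considered so far: electrophile + nucleophile -> acid set free + target; nucleophile + acid set free <-> protonated nucleophile; acid set free + free base <-> salt of the base; free base + target -> over-reaction product; electrophile + target <-> idle adduct
- in an amount of target, one idle adduct counts as one target
- what has gone from electrophile into another species counts as reacted, even if it can come back

1. part of the electrophile that has reacted at the end, Friday's
2. part of the electrophile that has reacted at the end, Saturday's
3. part of the electrophile that has reacted at the end, Thursday's
4. what raising the equivalents of free base from its lowest to its highest value here does to the part of the electrophile that has reacted (changes below 5 percentage points count as none) (it falls / no change / it rises)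

I keep the books on the electrophile at 50 min, averaging cedar and elm. Left as electrophile: 41.5 %. Held as target, its idle adduct counted once: 43.0 %. That leaves 15.5 % unbooked, which I enter as the second electrophile of the idle adduct, along with any target lost to over-reaction product; this entry is a reading and carries the scatter. The last two entries both count as reacted, so the question comes down to the first.

Cedar and elm, with 2.7 equiv and 4.9 equiv of free base, give my zero: the same electrophile in both, which is what I look for to call the base's effect invisible. At 50 min they differ by 1 percentage point, less than the scatter of 2 points.

So I use one number for this recipe: κ, an apparent pseudo-first-order loss of electrophile, which is the logarithm of charged over left, divided by the time, read from these runs as 0.0176 min⁻¹. It is an average over the run, with dilution, spent nucleophile and adduct lumped together, and it carries the scatter of the readings. Friday's, Saturday's and Thursday's share the electrophile and nucleophile charges of cedar and elm. Thursday's 5.10 equiv stands above elm's, and I stretch the zero that far. So at the time of the readings κ gives me 58.5 % reacted in each, which is the runs' average carried over, with no trend.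

The forecast says 58 %, 58 % and 58 %, trend no change, on the ground that “base loading, across nearly the whole range asked about, has no visible effect on consumption”.

The flasks give 58.8 %, 59.0 % and 59.1 %, trend no change, a change of 0.3 points.

    electrophile + nucleophile → acid set free + target (k = 0.00576 M⁻¹ s⁻¹)
    nucleophile + acid set free ⇌ protonated nucleophile, settled at all times (K = 6140 M⁻¹)
    acid set free + free base ⇌ salt of the base (K = 8700 M⁻¹, k = 0.491 M⁻¹ s⁻¹)
    free base + target → over-reaction product (k = 1.99 × 10⁻⁴ M⁻¹ s⁻¹)
    electrophile + target ⇌ idle adduct, settled at all times (K = 46.0 M⁻¹)

In Friday's, the electrophile and nucleophile step has 41 % of its turnover behind it after a fifth of the time, the salt step 5.0 %, and at 10.0 min protonated nucleophile stands at 0.00443 M against 1.43 × 10⁻⁴ M of salt of the base. At 50.0 min, free nucleophile stands at 61.1 % of its charge in Friday's and 63.5 % in Thursday's, while electrophile left stands at 41 % and 41 %. Friday's own κ comes to 0.0178 min⁻¹.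

Now take Friday's with 0.500 equiv of nucleophile, a quarter of the charge. If κ goes with the nucleophile charge, it becomes 0.00440 min⁻¹, which gives 19.7 % reacted. The computed flask gives 22.1 %.

The runs were generated by integration on assumed constants; the scatter is artificial.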